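**Retrosynthetic overview**

1. C10–C11: non-8-enyl Grignard adds under chelation control to a 2-formyloxolane that already carries the C7 stearate (sets C10, last step).
2. The formyl carbon C10 travels through the route as C2 of a thiazole and is released only then by dearomatizing that ring (N-methylation, hydride, hydrolysis). 2-Acetylthiazole, a bulk flavour chemical, supplies C8–C10.
3. The stearate is put on C7 while that is the only hydroxyl in the molecule, so the two alcohols never have to be told apart and no protecting group is used.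
4. The single ring (oxolane) is closed once, by the C9 hydroxyl displacing a C6 chloride with inversion. C9 comes from a 1,3-syn reduction, C7 from an anti-aldol of the acetylthiazole enolate with (R)-2-chloroheptanal.
5. C6 comes from organocatalytic α-chlorination of heptanal.

Assumption: the (2S,5S) antipode of 2,5-diphenylpyrrolidine is taken to be the one that delivers the (R)-chloride; if the sense is the opposite, the (2R,5R) catalyst is used and nothing else changes.

**Route**

Step 1
Reactants: 1 heptanal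
Product: 2 (2R)-2-chloroheptanal
Conditions: N-chlorosuccinimide (1.3 equiv), (2S,5S)-2,5-diphenylpyrrolidine (10 mol%), CH2Cl2, 0 °C to rt; pentane filtration, used at once
Reagents that add atoms: N-chlorosuccinimide, O=C1CCC(=O)N1Cl
Why: Enamine catalysis (Jørgensen-type organocatalytic α-chlorination): the C2-symmetric pyrrolidine shields one enamine face so that Cl is delivered to give the (R)-chloride (about 90–95% ee), which fixes the absolute configuration of the whole route.

Step 2
Reactants: 2 (2R)-2-chloroheptanal; 3 2-acetyl-1,3-thiazole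
Product: 5 (3S,4R)-4-chloro-3-hydroxy-1-(1,3-thiazol-2-yl)nonan-1-one, via lithium enolate 4 (not isolated)
Conditions: 3, LiN(SiMe3)2 (1.05 equiv), THF, −78 °C, 30 min; then 2, −78 °C, 20 min; NH4Cl (aq) at −78 °C
Reagents that add atoms: none
Why: Lithium-enolate aldol addition under Cornforth (polar Felkin–Anh) control: the enolate attacks the α-chloro aldehyde anti to the C–Cl dipole and gives the 3,4-anti chlorohydrin (new C3 = S, typically ≥10:1), the cold quench keeping the aldolate from closing an epoxide.

Step 3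
Reactants: 5 (3S,4R)-4-chloro-3-hydroxy-1-(1,3-thiazol-2-yl)nonan-1-one
Product: 7 (1R,3S,4R)-4-chloro-1-(1,3-thiazol-2-yl)nonane-1,3-diol, via diethylboron chelate 6 (not isolated)
Conditions: Et2BOMe (1.1 equiv), THF–MeOH (4:1), −78 °C; NaBH4 (1.2 equiv), −78 °C; MeOH quench and co-evaporation
Reagents that add atoms: none
Why: Narasaka–Prasad reduction: the boron chelate locks a half-chair and external hydride adds axially to give the 1,3-syn diol (new C1 = R, usually >10:1), leaving the secondary chloride and the thiazole untouched.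

Step 4
Reactants: 7 (1R,3S,4R)-4-chloro-1-(1,3-thiazol-2-yl)nonane-1,3-diol
Product: 8 (2S,3S,5R)-2-pentyl-5-(1,3-thiazol-2-yl)oxolan-3-ol
Conditions: AgOSO2CF3 (3 equiv), Ag2O (1.5 equiv), THF, rt to 50 °C
Reagents that add atoms: none
Why: Silver-assisted 5-exo-tet displacement of chloride by the C1 hydroxyl (Britton-type chlorodiol cyclization, an intramolecular Williamson reaction) runs with clean inversion (chloride carbon R to S), which makes pentyl and OH cis while the syn-diol makes the 2,5-substituents trans; silver also occupies the thiazole nitrogen and Ag2O takes up the acid.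

Step 5
Reactants: 8 (2S,3S,5R)-2-pentyl-5-(1,3-thiazol-2-yl)oxolan-3-ol; 9 octadecanoyl chloride
Product: 10 (2S,3S,5R)-2-pentyl-5-(1,3-thiazol-2-yl)oxolan-3-yl octadecanoate
Conditions: pyridine (3 equiv), 4-(dimethylamino)pyridine (5 mol%), CH2Cl2, 0 °C to rt
Reagents that add atoms: none
Why: Nucleophile-catalysed O-acylation of the only hydroxyl present proceeds with retention, so the stearate is placed on C7 without any selectivity question.

Step 6
Reactants: 10 (2S,3S,5R)-2-pentyl-5-(1,3-thiazol-2-yl)oxolan-3-yl octadecanoate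
Product: 13 (2S,3S,5R)-5-formyl-2-pentyloxolan-3-yl octadecanoate, via thiazolium triflate 11 (not isolated), via thiazolidine 12 (not isolated)
Conditions: MeOSO2CF3 (1.3 equiv), MeCN, 4 Å sieves, rt; evaporate; NaBH4 (2 equiv), MeOH, −10 °C, 10 min; AgNO3 (1.5 equiv), MeCN–H2O (10:1), pH 7 buffer, rt, 15 min
Reagents that add atoms: water, O
Why: Dondoni thiazole-to-formyl unmasking: N-methylation turns the aromatic ring into a thiazolium that takes up hydride to the non-aromatic thiazolidine, and silver-assisted hydrolysis of this N,S-acetal releases the aldehyde; no stereocenter is formed and the ring-oxygen-bearing carbon next to the heterocycle is known to keep its configuration in this sequence.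

Step 7
Reactants: 13 (2S,3S,5R)-5-formyl-2-pentyloxolan-3-yl octadecanoate; 14 9-bromonon-1-ene
Product: 16 (2S,3S,5R)-5-[(1R)-1-hydroxydec-9-en-1-yl]-2-pentyloxolan-3-yl octadecanoate, via Grignard reagent 15 (not isolated)
Conditions: 14, Mg, Et2O, 35 °C; separately 13, MgBr2·OEt2 (2 equiv), CH2Cl2, −78 °C; add the Grignard solution (1.3 equiv), −78 °C, 1 h; NH4Cl (aq)
Reagents that add atoms: none
Why: Grignard addition under Cram-chelate control: magnesium bridges the aldehyde oxygen and the ring oxygen, the nucleophile enters from the face away from the ring CH2 and gives the threo (9R,10R) carbinol (new C10 = R, typically 5–10:1), the aldehyde reacting far faster than the ester at −78 °C.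

**Compound list**

1 | heptanal | CCCCCCC=O | starting material
2 | (2R)-2-chloroheptanal | CCCCC[C@@H](Cl)C=O | intermediate
3 | 2-acetyl-1,3-thiazole | CC(=O)c1nccs1 | starting material
4 | lithium 1-(1,3-thiazol-2-yl)ethen-1-olate (lithium enolate of 3) | C=C(O[Li])c1nccs1 | intermediate
5 | (3S,4R)-4-chloro-3-hydroxy-1-(1,3-thiazol-2-yl)nonan-1-one | O=C(C[C@H](O)[C@H](Cl)CCCCC)c1nccs1 | intermediate
6 | (3S,4R)-4-chloro-3-[(diethylboranyl)oxy]-1-(1,3-thiazol-2-yl)nonan-1-one (boron chelate of 5) | O=C(C[C@H](OB(CC)CC)[C@H](Cl)CCCCC)c1nccs1 | intermediate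
7 | (1R,3S,4R)-4-chloro-1-(1,3-thiazol-2-yl)nonane-1,3-diol | O[C@H](C[C@H](O)[C@H](Cl)CCCCC)c1nccs1 | intermediate
8 | (2S,3S,5R)-2-pentyl-5-(1,3-thiazol-2-yl)oxolan-3-ol | c1csc(n1)[C@H]2C[C@H](O)[C@H](CCCCC)O2 | intermediate
9 | octadecanoyl chloride (stearoyl chloride) | CCCCCCCCCCCCCCCCCC(=O)Cl | starting material
10 | (2S,3S,5R)-2-pentyl-5-(1,3-thiazol-2-yl)oxolan-3-yl octadecanoate | c1csc(n1)[C@H]2C[C@H](OC(=O)CCCCCCCCCCCCCCCCC)[C@H](CCCCC)O2 | intermediate
11 | 3-methyl-2-[(2R,4S,5S)-4-(octadecanoyloxy)-5-pentyloxolan-2-yl]-1,3-thiazol-3-ium trifluoromethanesulfonate | C[n+]1ccsc1[C@H]2C[C@H](OC(=O)CCCCCCCCCCCCCCCCC)[C@H](CCCCC)O2.[O-]S(=O)(=O)C(F)(F)F | intermediate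
12 | (2S,3S,5R)-5-(3-methyl-1,3-thiazolidin-2-yl)-2-pentyloxolan-3-yl octadecanoate (both epimers at the thiazolidine carbon) | CN1CCSC1[C@H]2C[C@H](OC(=O)CCCCCCCCCCCCCCCCC)[C@H](CCCCC)O2 | intermediate
13 | (2S,3S,5R)-5-formyl-2-pentyloxolan-3-yl octadecanoate | O=C[C@H]1C[C@H](OC(=O)CCCCCCCCCCCCCCCCC)[C@H](CCCCC)O1 | intermediate
14 | 9-bromonon-1-ene | C=CCCCCCCCBr | starting material
15 | non-8-en-1-ylmagnesium bromide | C=CCCCCCCC[Mg]Br | intermediate
16 | (2S,3S,5R)-5-[(1R)-1-hydroxydec-9-en-1-yl]-2-pentyloxolan-3-yl octadecanoate | C=CCCCCCCC[C@@H](O)[C@H]1C[C@H](OC(=O)CCCCCCCCCCCCCCCCC)[C@H](CCCCC)O1 | target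

**Step count**

Total step count: 7. Longest linear sequence: 7 steps (1 to 16); compounds 3, 9 and 14 each enter once.

**Steps most likely to fail, with fallbacks**

Step 7. The chelate-controlled addition may give a poor threo:erythro ratio, or the Grignard reagent may touch the ester. The fallback replaces substrate-controlled C–C addition by reagent-controlled reduction. It sets out from 13: the Grignard addition is run without chelation control and the carbinol mixture, 16 together with (2S,3S,5R)-5-[(1S)-1-hydroxydec-9-en-1-yl]-2-pentyloxolan-3-yl octadecanoate F7, is taken on without separation. Dess–Martin periodinane with NaHCO3 in CH2Cl2 converges both to (2S,3S,5R)-5-(dec-9-enoyl)-2-pentyloxolan-3-yl octadecanoate F8. Reduction with (S)-2-methyl-CBS-oxazaborolidine and catecholborane in toluene at −78 °C (oxolanyl as the large group) gives the (R)-carbinol, and the route is back at 16.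

Step 6. Borohydride may attack the stearate, or the aldehyde may epimerize next to the ring oxygen during the three operations. The fallback takes the ester out of the reductive step by unmasking one stage earlier and acylating afterwards. It sets out from 8: methyl triflate gives 2-[(2R,4S,5S)-4-hydroxy-5-pentyloxolan-2-yl]-3-methyl-1,3-thiazol-3-ium trifluoromethanesulfonate F4, and NaBH4 in MeOH gives (2S,3S,5R)-5-(3-methyl-1,3-thiazolidin-2-yl)-2-pentyloxolan-3-ol F5. AgNO3 in MeCN–H2O then releases (2R,4S,5S)-4-hydroxy-5-pentyloxolane-2-carbaldehyde F6, whose trans hydroxyl cannot form a lactol. Acylation of F6 with 9 and pyridine at 0 °C returns the route to 13.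

Step 4. Silver may be sequestered by the thiazole, the thiazole nitrogen may be alkylated by the chloride, or the neighbouring hydroxyl may close an epoxide. The fallback replaces the silver-promoted cyclization of the free diol by a base-mediated alkoxide closure with the competing hydroxyl capped. It sets out from 5: MOMCl and i-Pr2NEt in CH2Cl2 give (3S,4R)-4-chloro-3-(methoxymethoxy)-1-(1,3-thiazol-2-yl)nonan-1-one F1. Transfer hydrogenation with RuCl(p-cymene)[(R,R)-TsDPEN] in HCO2H/Et3N sets the carbinol by catalyst control and gives (1R,3S,4R)-4-chloro-3-(methoxymethoxy)-1-(1,3-thiazol-2-yl)nonan-1-ol F2. NaH in THF closes the ring through the alkoxide with inversion at the chloride carbon to give 2-[(2R,4S,5S)-4-(methoxymethoxy)-5-pentyloxolan-2-yl]-1,3-thiazole F3. HCl in MeOH removes the methoxymethyl group and the route is back at 8.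

**Further compounds**

F1 | step 4 | (3S,4R)-4-chloro-3-(methoxymethoxy)-1-(1,3-thiazol-2-yl)nonan-1-one | O=C(C[C@H](OCOC)[C@H](Cl)CCCCC)c1nccs1
F2 | step 4 | (1R,3S,4R)-4-chloro-3-(methoxymethoxy)-1-(1,3-thiazol-2-yl)nonan-1-ol | O[C@H](C[C@H](OCOC)[C@H](Cl)CCCCC)c1nccs1
F3 | step 4 | 2-[(2R,4S,5S)-4-(methoxymethoxy)-5-pentyloxolan-2-yl]-1,3-thiazole | c1csc(n1)[C@H]2C[C@H](OCOC)[C@H](CCCCC)O2
F4 | step 6 | 2-[(2R,4S,5S)-4-hydroxy-5-pentyloxolan-2-yl]-3-methyl-1,3-thiazol-3-ium trifluoromethanesulfonate | C[n+]1ccsc1[C@H]2C[C@H](O)[C@H](CCCCC)O2.[O-]S(=O)(=O)C(F)(F)F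
F5 | step 6 | (2S,3S,5R)-5-(3-methyl-1,3-thiazolidin-2-yl)-2-pentyloxolan-3-ol | CN1CCSC1[C@H]2C[C@H](O)[C@H](CCCCC)O2
F6 | step 6 | (2R,4S,5S)-4-hydroxy-5-pentyloxolane-2-carbaldehyde | O=C[C@H]1C[C@H](O)[C@H](CCCCC)O1
F7 | step 7 | (2S,3S,5R)-5-[(1S)-1-hydroxydec-9-en-1-yl]-2-pentyloxolan-3-yl octadecanoate | C=CCCCCCCC[C@H](O)[C@H]1C[C@H](OC(=O)CCCCCCCCCCCCCCCCC)[C@H](CCCCC)O1
F8 | step 7 | (2S,3S,5R)-5-(dec-9-enoyl)-2-pentyloxolan-3-yl octadecanoate | C=CCCCCCCCC(=O)[C@H]1C[C@H](OC(=O)CCCCCCCCCCCCCCCCC)[C@H](CCCCC)O1
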